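**Plan**
1. Numbering: each half is numbered as a labdane, the acid half C1–C20 and the alcohol half C1'–C20'; the central cyclohexene is C12, C13(=C14), C15, C15', C14'.
2. Enabling feature: the alcohol-half decalin (ring A' = C1'–C5', C10'; ring B' = C5'–C10') with its C11' methylene is an (E,E)-farnesyl chain folded chair–chair. Its C18' hydroxymethyl makes C3'=C4' an allylic alcohol (site for an epoxide trigger), and the C17' methyl on C8' supplies the hydrogen lost on forming the exocyclic methylene.
3. Cuts (retro): C4'–C5' and C9'–C10' (Cp2TiCl radical bicyclization, ring A' then ring B'); C11'–C12' (alkenylalane–allyl acetate coupling); C12–C14' and C15–C15' (Diels–Alder); C4–C5 and C9–C10 (same bicyclization); C11–C12 (same coupling).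
4. Forward: one C15 block 3 from farnesyl acetate is used twice. Order: left chain, rings A and B, central ring, C13' alkyne, right chain, ring A', ring B' last.
5. Stereochemistry: Sharpless epoxidation with L-(+)-tartrate (twice) fixes C3/C3', relayed through chair–chair transition states to C4, C5, C9, C10 and their primed counterparts. An (R)-benzyloxazolidinone acrylimide fixes C12 and C14' (endo, cis). Olefin geometries come from the (E,E)-farnesyl unit and syn-carboalumination.
6. Helpers: the 3- and 3'-hydroxyls are removed by Barton–McCombie reduction; C18 travels as a TBS ether and is oxidised at the end, C18' as a TBDPS ether.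

Key step: step 14

Remark on the chemistry: (2E,6E)-farnesyl acetate, but-1-en-3-yne (as a solution), (R)-4-benzyl-oxazolidin-2-one and acryloyl chloride are taken as purchased. α/β refer to the usual labdane drawing (C20 methyl β). "Left core" means the 5α,9α,10β-labd-8(17)-ene bicycle C1–C11 with C17, C19 (4β-methyl) and C20; "central ring" means the cis-(12S,14'S) cyclohexene defined above.

Step 1
Reactants: 1 (2E,6E)-farnesyl acetate
Product: 2 (2E,6E,10E)-12-hydroxy-3,7,11-trimethyldodeca-2,6,10-trienyl acetate
Conditions: SeO2 (0.1 equiv), salicylic acid (0.1 equiv), t-BuOOH (3 equiv), CH2Cl2, rt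
Reagents that add atoms: tert-butyl hydroperoxide CC(C)(C)OO; selenium dioxide O=[Se]=O (catalytic oxygen carrier)
Why: The SeO2/t-BuOOH allylic oxidation (ene reaction, then [2,3]-sigmatropic shift) should hydroxylate the E-methyl of the terminal trisubstituted olefin, the most electron-rich and least hindered one (C2=C3 is deactivated by the allylic acetate), giving the E-allylic alcohol without creating a stereocentre.

Step 2
Reactants: 2 (2E,6E,10E)-12-hydroxyfarnesyl acetate
Product: 3 (2E,6E,10E)-3,7,11-trimethyl-12-(triethylsilyloxy)dodeca-2,6,10-trienyl acetate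
Conditions: Et3SiCl, imidazole, CH2Cl2, 0 °C
Reagents that add atoms: chlorotriethylsilane CC[Si](Cl)(CC)CC
Why: Standard silylation of a primary allylic alcohol; the triethylsilyl ether masks the hydroxyl from the organoaluminium reagents of the coupling steps and is labile enough to be removed afterwards by dilute acetic acid.

Step 3
Reactants: 3 C15 acetate; 4 but-1-en-3-yne
Product: 7 (2E,6E,10E,13E)-2,6,10,14-tetramethylhexadeca-2,6,10,13,15-pentaen-1-ol, via dienylalane 5 (not isolated), via triethylsilyl ether 6 (not isolated)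
Conditions: 4 (1.5 equiv), Me3Al (2 equiv), Cp2ZrCl2 (0.25 equiv), ClCH2CH2Cl, 0 °C to rt; then 3, Pd(PPh3)4 (5 mol%), THF, rt; aq. potassium sodium tartrate; then AcOH–THF–H2O (3:1:1), rt
Reagents that add atoms: trimethylaluminium C[Al](C)C
Why: Negishi carboalumination adds Me–Al syn across the alkyne to give the (E)-dienylalane, and the zerovalent-palladium-catalysed alkenyl–allyl coupling with the allylic acetate occurs at the primary allyl terminus with retention of both olefin geometries, so C12=C13 and the future C8=C9 olefin are both E; aqueous acetic acid then frees the primary alcohol.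

Step 4
Reactants: 7 pentaenol
Product: 9 tert-butyldimethylsilyl ether of (2S,3S)-2,3-epoxy-2,6,10,14-tetramethylhexadeca-6E,10E,13E,15-tetraen-1-ol, via epoxy alcohol 8 (not isolated)
Conditions: Ti(OiPr)4 (0.1 equiv), L-(+)-diethyl tartrate (0.12 equiv), t-BuOOH (2 equiv), 4 Å MS, CH2Cl2, −20 °C; then P(OMe)3; then imidazole, t-BuMe2SiCl, 0 °C to rt
Reagents that add atoms: tert-butyl hydroperoxide CC(C)(C)OO; tert-butyldimethylsilyl chloride CC(C)(C)[Si](C)(C)Cl
Why: Katsuki–Sharpless asymmetric epoxidation touches only the allylic alcohol olefin (C3=C4) among five double bonds, and L-(+)-tartrate delivers oxygen to the face that gives the (2S,3S)-epoxy alcohol (C3 S and C4 S in labdane numbering); silylation in the same flask (in situ derivatisation) protects the alcohol for the radical step.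

Step 5
Reactants: 9 epoxy silyl ether
Product: 10 18-(tert-butyldimethylsilyloxy)labda-8(17),12E,14-trien-3β-ol (5α-H; 9α-H; 10β-CH3; 4β-CH3)
Conditions: Cp2TiCl2 (2.5 equiv), Mn dust (8 equiv), THF, rt; 9 added over 4 h (final 0.01 M); dilute HCl work-up
Reagents that add atoms: none
Why: In this Cp2TiCl-mediated reductive epoxide opening and radical polyene cyclization the tertiary C4 radical closes ring A (6-endo, C4–C5) and the C10 radical closes ring B (6-endo, C9–C10) through a chair–chair array with the C3–O–Ti group equatorial, so C3 relays its configuration to C5 (α-H), C10 (β-CH3) and C9 (α-H), the larger CH2OTBS group takes the equatorial 4α position, and titanium-assisted loss of a C17 hydrogen gives the exocyclic olefin; the conjugated diene cannot be reached intramolecularly and high dilution limits intermolecular addition to it.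

Step 6
Reactants: 11 (R)-4-benzyl-oxazolidin-2-one; 12 acryloyl chloride
Product: 13 (R)-3-acryloyl-4-benzyl-oxazolidin-2-one
Conditions: MeMgBr (1.0 equiv), THF, 0 °C; then 12, −78 °C
Reagents that add atoms: none
Why: N-Acylation of the bromomagnesium salt of the oxazolidinone with acryloyl chloride is the standard preparation of this dienophile and leaves the auxiliary stereocentre untouched.

Step 7
Reactants: 10 labdatrienol; 13 (R)-acrylimide
Product: 14 imide: left core (3β-OH; 18-OTBS)–central ring–C14'-carbonyl-N-[(R)-4-benzyl-2-oxo-oxazolidin-3-yl]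
Conditions: 13 (1.5 equiv), Et2AlCl (3 equiv), CH2Cl2, −78 °C; 1 M HCl work-up
Reagents that add atoms: none
Why: In this auxiliary-controlled, Lewis acid-promoted Diels–Alder reaction Et2AlCl forms the cationic chelate of the s-cis acryloyl imide, the benzyl group of the (R)-auxiliary shields the Cα Si face, and the diene adds to the Re face through the endo transition state to give the cis (12S,14'S) ring; the C12–C14' ("ortho") orientation should follow from the terminal alkyl group of this (E)-1,2-dialkyl diene, as with 1-vinylcyclohexene, and one equivalent of Et2AlCl is consumed by the free 3-hydroxyl.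

Step 8
Reactants: 14 hydroxy imide
Product: 16 imide: left core (18-OTBS)–central ring–C14'-carbonyl-N-[(R)-4-benzyl-2-oxo-oxazolidin-3-yl], via imidazolyl thiocarbonate 15 (not isolated)
Conditions: 1,1'-thiocarbonyldiimidazole (2 equiv), toluene, 90 °C; then Bu3SnH (3 equiv), AIBN (0.2 equiv), 110 °C
Reagents that add atoms: none
Why: Barton–McCombie deoxygenation run in one flask converts the hindered equatorial 3β-hydroxyl into its imidazol-1-yl thiocarbonate and reduces the derived C3 radical with Bu3SnH (routinely done in the presence of acyl oxazolidinones); the isolated olefins are inert and C3 becomes a methylene, so no stereocentre is at risk.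

Step 9
Reactants: 16 imide
Product: 18 carboxylic acid: left core (18-OTBS)–central ring–C14'-CO2H, via peroxy acid 17 (not isolated)
Conditions: LiOH, H2O2, THF–H2O (3:1), 0 °C; then aq. Na2SO3; 1 M HCl to pH 3
Reagents that add atoms: hydrogen peroxide OO
Why: Lithium hydroperoxide attacks the exocyclic imide carbonyl selectively even in hindered acyl oxazolidinones and does not epimerise the α-centre C14'; sulfite reduces the peracid and the auxiliary 11 is recovered.

Step 10
Reactants: 18 carboxylic acid
Product: 19 methyl ketone: left core (18-OTBS)–central ring–C14'-C(=O)CH3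
Conditions: MeLi (3 equiv), Et2O–THF, 0 °C; inverse quench into cold 1 M HCl
Reagents that add atoms: methyllithium [Li]C
Why: Methyllithium adds to the lithium carboxylate to give a stable geminal dialkoxide that collapses to the methyl ketone only on work-up (the classical acid-to-methyl ketone conversion), and the cold acidic quench avoids base-mediated epimerisation of the cis C14' centre.

Step 11
Reactants: 19 methyl ketone
Product: 21 alkyne: left core (18-OTBS)–central ring–C14'-C≡CH, via enol phosphate 20 (not isolated)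
Conditions: LiN(iPr)2 (1.1 equiv), THF, −78 °C; ClP(O)(OEt)2, −78 to 0 °C; then LiN(iPr)2 (2.5 equiv), −78 °C to rt; aq. NH4Cl
Reagents that add atoms: none
Why: Kinetic deprotonation occurs at the methyl group and not at the hindered C14' methine, the enolate is trapped as the enol phosphate, and a second deprotonation eliminates diethyl phosphate to give the terminal alkyne (the methyl ketone-to-alkyne protocol that precedes carboalumination in terpenoid synthesis), so C14' keeps its configuration.

Step 12
Reactants: 21 alkyne; 3 C15 acetate (second portion)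
Product: 24 allylic alcohol: left core (18-OTBS)–central ring–C14'-(E)-C13'(CH3)=C12'H–C11'H2-[(2E,6E,10E)-farnesyl chain C9' to C4' ending in C18'H2OH], via alkenylalane 22 (not isolated), via triethylsilyl ether 23 (not isolated)
Conditions: Me3Al (3 equiv), Cp2ZrCl2 (0.5 equiv), ClCH2CH2Cl, rt; then 3 (1.2 equiv), Pd(PPh3)4 (5 mol%), THF, rt; aq. potassium sodium tartrate; then AcOH–THF–H2O (3:1:1), rt
Reagents that add atoms: trimethylaluminium C[Al](C)C
Why: The second Negishi carboalumination installs the C16' methyl and places aluminium on C12' trans to C14', and the zerovalent-palladium-catalysed coupling with the allylic acetate forms C11'–C12' with retention, giving the 12'E and 8'E olefins; dilute acetic acid removes only the triethylsilyl group, while the neopentyl-type TBS ether at C18 remains.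

Step 13
Reactants: 24 allylic alcohol
Product: 26 (3'S,4'S)-3',4'-epoxide of 24 as its C18' tert-butyldiphenylsilyl ether, via epoxy alcohol 25 (not isolated)
Conditions: Ti(OiPr)4 (0.1 equiv), L-(+)-diethyl tartrate (0.12 equiv), t-BuOOH (2 equiv), 4 Å MS, CH2Cl2, −20 °C; then P(OMe)3; then imidazole, t-BuPh2SiCl, 0 °C to rt
Reagents that add atoms: tert-butyl hydroperoxide CC(C)(C)OO; tert-butyldiphenylsilyl chloride CC(C)(C)[Si](Cl)(c1ccccc1)c1ccccc1
Why: Only C3'=C4', the olefin carrying the C18' hydroxymethyl, is an allylic alcohol, so the Katsuki–Sharpless epoxidation is site-selective among six double bonds and, under reagent control by L-(+)-tartrate, gives the (3'S,4'S)-epoxide; the TBDPS group is chosen to survive the oxidation of step 16.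

Step 14
Reactants: 26 epoxy polyene
Product: 27 bis-decalin: left core (18-OTBS)–central ring–C14'-(E)-C13'(CH3)=C12'H–C11'H2–right core (3'β-OH; 18'-OTBDPS; 8'(17')-ene; 5'α-H; 9'α-H; 10'β-CH3; 4'β-CH3)
Conditions: Cp2TiCl2 (2.5 equiv), Mn dust (8 equiv), THF, rt; 26 added over 6 h (final 0.01 M); dilute HCl work-up
Reagents that add atoms: none
Why: Cp2TiCl (trivalent titanium, made in the flask from Cp2TiCl2 and Mn) opens the C3'–C4' epoxide by single-electron transfer at the more substituted carbon to give a β-titanoxy tertiary C4' radical, which closes ring A' by 6-endo-trig attack on C5' of the C5'=C10' olefin; the C10' radical then closes ring B' by 6-endo-trig attack on C9' of the C8'=C9' olefin, and the tertiary C8' radical is captured by a second Cp2TiCl and loses a hydrogen of the C17' methyl to give the exocyclic C8'=C17' olefin. The closest known reaction type is the Cp2TiCl-mediated reductive cyclization of epoxypolyprenes, a radical mimic of the terpene cyclase reaction, including epoxides that carry a silyloxymethyl group. The C3' centre from step 13 keeps its O–Ti group equatorial in a chair–chair array and so fixes the absolute sense of folding: anti addition across the two E olefins gives 5'α-H and 10'β-CH3 (trans fusion) and the equatorial C11' chain at C9' (9'α-H). The planar C4' radical should bond with its larger CH2OTBDPS group equatorial, away from the developing 1,3-diaxial contact with the C10' methyl, which gives 4'α-CH2O and 4'β-CH3. The step needs chemoselectivity among five olefins and a regioselective termination: only the epoxide reacts with Cp2TiCl, each radical attacks the less substituted olefin carbon to give a tertiary radical, and the C8' radical finds no further partner because C12'=C13' could be reached only in a 4-exo or 5-endo mode and the other olefins are remote. Slow addition at high dilution keeps intermolecular radical addition and premature reduction low.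

Step 15
Reactants: 27 hydroxy bis-decalin
Product: 29 3'-deoxy compound: left core (18-OTBS)–central ring–side chain–right core (18'-OTBDPS), via imidazolyl thiocarbonate 28 (not isolated)
Conditions: 1,1'-thiocarbonyldiimidazole (2 equiv), toluene, 90 °C; then Bu3SnH (3 equiv), AIBN (0.2 equiv), 110 °C
Reagents that add atoms: none
Why: The same one-flask Barton–McCombie deoxygenation removes the 3'β-hydroxyl, the only free hydroxyl, the C3' radical having no olefin within reach; both silyl ethers and the four isolated olefins are inert.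

Step 16
Reactants: 29 bis-silyl ether
Product: 30 carboxylic acid: left core (18-CO2H)–central ring–side chain–right core (18'-OTBDPS)
Conditions: CrO3, H2SO4, H2O, acetone, 0 °C (Jones conditions), short reaction time; 2-propanol quench
Reagents that add atoms: water O
Why: Under Jones conditions the primary TBS ether is hydrolysed and the liberated neopentyl alcohol is oxidised through the aldehyde hydrate to the carboxylic acid in one operation, whereas the more acid-stable TBDPS ether at C18' should persist; low temperature and short exposure are chosen to spare the exocyclic olefins.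

Step 17
Reactants: 30 silyl ether acid
Product: 31 target CNP0316988.1
Conditions: Bu4NF (3 equiv), THF, rt to 40 °C; aq. NH4Cl, then dilute HCl
Reagents that add atoms: none
Why: Fluoride cleaves the Si–O bond of the primary TBDPS ether, nothing else in the molecule reacts, and acidification returns the free carboxylic acid.

**Compound list**
1 | (2E,6E)-farnesyl acetate | CC(C)=CCC/C(C)=C/CC/C(C)=C/COC(C)=O | starting material
2 | (2E,6E,10E)-12-hydroxy-3,7,11-trimethyldodeca-2,6,10-trienyl acetate | OC/C(C)=C/CC/C(C)=C/CC/C(C)=C/COC(C)=O | intermediate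
3 | (2E,6E,10E)-3,7,11-trimethyl-12-(triethylsilyloxy)dodeca-2,6,10-trienyl acetate | CC[Si](CC)(CC)OC/C(C)=C/CC/C(C)=C/CC/C(C)=C/COC(C)=O | intermediate
4 | but-1-en-3-yne | C=CC#C | starting material
5 | dimethyl[(1E)-2-methylbuta-1,3-dienyl]alane | C[Al](C)/C=C(\C)C=C | intermediate (not isolated)
6 | triethylsilyl ether of 7 | CC[Si](CC)(CC)OC/C(C)=C/CC/C(C)=C/CC/C(C)=C/C/C=C(\C)C=C | intermediate (not isolated)
7 | (2E,6E,10E,13E)-2,6,10,14-tetramethylhexadeca-2,6,10,13,15-pentaen-1-ol | OC/C(C)=C/CC/C(C)=C/CC/C(C)=C/C/C=C(\C)C=C | intermediate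
8 | (2S,3S)-2,3-epoxy-2,6,10,14-tetramethylhexadeca-6E,10E,13E,15-tetraen-1-ol | OC[C@]1(C)O[C@H]1CC/C(C)=C/CC/C(C)=C/C/C=C(\C)C=C | intermediate (not isolated)
9 | tert-butyldimethylsilyl ether of 8 | CC(C)(C)[Si](C)(C)OC[C@]1(C)O[C@H]1CC/C(C)=C/CC/C(C)=C/C/C=C(\C)C=C | intermediate
10 | 18-(tert-butyldimethylsilyloxy)labda-8(17),12E,14-trien-3β-ol | C=C1CC[C@@H]2[C@](C)(CC[C@H](O)[C@@]2(C)CO[Si](C)(C)C(C)(C)C)[C@H]1C/C=C(\C)C=C | intermediate
11 | (R)-4-benzyl-oxazolidin-2-one | O=C1N[C@H](Cc2ccccc2)CO1 | starting material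
12 | acryloyl chloride | C=CC(=O)Cl | starting material
13 | (R)-3-acryloyl-4-benzyl-oxazolidin-2-one | C=CC(=O)N1[C@H](Cc2ccccc2)COC1=O | intermediate
14 | Diels–Alder imide, 3β-hydroxy, 18-OTBS, (12S,14'S) | C=C1CC[C@@H]2[C@](C)(CC[C@H](O)[C@@]2(C)CO[Si](C)(C)C(C)(C)C)[C@H]1C[C@@H]1C(C)=CCC[C@@H]1C(=O)N1[C@H](Cc2ccccc2)COC1=O | intermediate
15 | 3β-O-(imidazol-1-ylthiocarbonyl) derivative of 14 | C=C1CC[C@@H]2[C@](C)(CC[C@H](OC(=S)n3ccnc3)[C@@]2(C)CO[Si](C)(C)C(C)(C)C)[C@H]1C[C@@H]1C(C)=CCC[C@@H]1C(=O)N1[C@H](Cc2ccccc2)COC1=O | intermediate (not isolated)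
16 | 3-deoxy imide | C=C1CC[C@@H]2[C@](C)(CCC[C@@]2(C)CO[Si](C)(C)C(C)(C)C)[C@H]1C[C@@H]1C(C)=CCC[C@@H]1C(=O)N1[C@H](Cc2ccccc2)COC1=O | intermediate
17 | C14' peroxycarboxylic acid | C=C1CC[C@@H]2[C@](C)(CCC[C@@]2(C)CO[Si](C)(C)C(C)(C)C)[C@H]1C[C@@H]1C(C)=CCC[C@@H]1C(=O)OO | intermediate (not isolated)
18 | C14' carboxylic acid | C=C1CC[C@@H]2[C@](C)(CCC[C@@]2(C)CO[Si](C)(C)C(C)(C)C)[C@H]1C[C@@H]1C(C)=CCC[C@@H]1C(=O)O | intermediate
19 | C14' methyl ketone | C=C1CC[C@@H]2[C@](C)(CCC[C@@]2(C)CO[Si](C)(C)C(C)(C)C)[C@H]1C[C@@H]1C(C)=CCC[C@@H]1C(C)=O | intermediate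
20 | diethyl enol phosphate of 19 | C=C1CC[C@@H]2[C@](C)(CCC[C@@]2(C)CO[Si](C)(C)C(C)(C)C)[C@H]1C[C@@H]1C(C)=CCC[C@@H]1C(=C)OP(=O)(OCC)OCC | intermediate (not isolated)
21 | C14' ethynyl compound | C=C1CC[C@@H]2[C@](C)(CCC[C@@]2(C)CO[Si](C)(C)C(C)(C)C)[C@H]1C[C@@H]1C(C)=CCC[C@@H]1C#C | intermediate
22 | (E)-alkenyl(dimethyl)alane from 21 | C=C1CC[C@@H]2[C@](C)(CCC[C@@]2(C)CO[Si](C)(C)C(C)(C)C)[C@H]1C[C@@H]1C(C)=CCC[C@@H]1/C(C)=C/[Al](C)C | intermediate (not isolated)
23 | triethylsilyl ether of 24 | C=C1CC[C@@H]2[C@](C)(CCC[C@@]2(C)CO[Si](C)(C)C(C)(C)C)[C@H]1C[C@@H]1C(C)=CCC[C@@H]1/C(C)=C/C/C=C(\C)CC/C=C(\C)CC/C=C(\C)CO[Si](CC)(CC)CC | intermediate (not isolated)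
24 | allylic alcohol with acyclic right chain | C=C1CC[C@@H]2[C@](C)(CCC[C@@]2(C)CO[Si](C)(C)C(C)(C)C)[C@H]1C[C@@H]1C(C)=CCC[C@@H]1/C(C)=C/C/C=C(\C)CC/C=C(\C)CC/C=C(\C)CO | intermediate
25 | (3'S,4'S)-epoxy alcohol | C=C1CC[C@@H]2[C@](C)(CCC[C@@]2(C)CO[Si](C)(C)C(C)(C)C)[C@H]1C[C@@H]1C(C)=CCC[C@@H]1/C(C)=C/C/C=C(\C)CC/C=C(\C)CC[C@@H]3O[C@@]3(C)CO | intermediate (not isolated)
26 | (3'S,4'S)-epoxide, 18'-OTBDPS | C=C1CC[C@@H]2[C@](C)(CCC[C@@]2(C)CO[Si](C)(C)C(C)(C)C)[C@H]1C[C@@H]1C(C)=CCC[C@@H]1/C(C)=C/C/C=C(\C)CC/C=C(\C)CC[C@@H]3O[C@@]3(C)CO[Si](c3ccccc3)(c3ccccc3)C(C)(C)C | intermediate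
27 | bis-decalin, 3'β-hydroxy, 18-OTBS, 18'-OTBDPS | C=C1CC[C@@H]2[C@](C)(CCC[C@@]2(C)CO[Si](C)(C)C(C)(C)C)[C@H]1C[C@@H]1C(C)=CCC[C@@H]1/C(C)=C/C[C@H]1C(=C)CC[C@H]2[C@](C)(CO[Si](c3ccccc3)(c3ccccc3)C(C)(C)C)[C@@H](O)CC[C@]12C | intermediate
28 | 3'β-O-(imidazol-1-ylthiocarbonyl) derivative of 27 | C=C1CC[C@@H]2[C@](C)(CCC[C@@]2(C)CO[Si](C)(C)C(C)(C)C)[C@H]1C[C@@H]1C(C)=CCC[C@@H]1/C(C)=C/C[C@H]1C(=C)CC[C@H]2[C@](C)(CO[Si](c3ccccc3)(c3ccccc3)C(C)(C)C)[C@@H](OC(=S)n3ccnc3)CC[C@]12C | intermediate (not isolated)
29 | 3'-deoxy bis-silyl ether | C=C1CC[C@@H]2[C@](C)(CCC[C@@]2(C)CO[Si](C)(C)C(C)(C)C)[C@H]1C[C@@H]1C(C)=CCC[C@@H]1/C(C)=C/C[C@H]1C(=C)CC[C@H]2[C@](C)(CO[Si](c3ccccc3)(c3ccccc3)C(C)(C)C)CCC[C@]12C | intermediate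
30 | 18-oic acid, 18'-OTBDPS | C=C1CC[C@@H]2[C@](C)(CCC[C@@]2(C)C(=O)O)[C@H]1C[C@@H]1C(C)=CCC[C@@H]1/C(C)=C/C[C@H]1C(=C)CC[C@H]2[C@](C)(CO[Si](c3ccccc3)(c3ccccc3)C(C)(C)C)CCC[C@]12C | intermediate
31 | CNP0316988.1 | C=C1CC[C@@H]2[C@](C)(CCC[C@@]2(C)C(=O)O)[C@H]1C[C@@H]1C(C)=CCC[C@@H]1/C(C)=C/C[C@H]1C(=C)CC[C@H]2[C@](C)(CO)CCC[C@]12C | target

**Step count**
Total steps: 17. Longest linear sequence: 16 steps from 1 (steps 1–5 and 7–17); step 6 is a one-step branch.

**Steps most likely to fail**

Step 14. The radical relay may be cut short: the C10' or C8' radical can pick up a hydrogen atom from THF or from titanium-bound water before ring B' closes or before the exocyclic olefin is released, and the planar C4' radical may bond from both faces. The fallback changes from the radical to the polar manifold. It sets out from 26: MeAlCl2 in CH2Cl2 at −78 °C should trigger the cationic epoxy-olefin bicyclization, in which SN2-like anti opening at C4' fixes that centre stereospecifically (the E-disposed CH2OTBDPS becomes 4'α). Proton loss from the C8' cation is expected to give 27 together with its 7'-ene isomer F1, to be separated on AgNO3-impregnated silica; the route is rejoined at 27.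

Step 5. The tertiary radicals may add to the conjugated C12–C15 diene of a second molecule, so that oligomerisation competes with ring closure. The fallback changes the order of events so that no diene is present during the cascade. It sets out from 7 (with 13): Diels–Alder reaction with 13 and Et2AlCl in CH2Cl2 at −78 °C should give the acyclic-chain cycloadduct F2. Sharpless epoxidation with L-(+)-diethyl tartrate then gives the epoxy alcohol F3, and t-BuMe2SiCl/imidazole gives the silyl ether F4. Cp2TiCl bicyclization of F4 would deliver 14 directly, where the route is rejoined; the price is a possible further ring closure of the C8 radical onto the central olefin.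

Step 16. The acidic medium may move the two exocyclic double bonds into the rings, and slow hydrolysis of the hindered neopentyl TBS ether may force an exposure long enough to erode the TBDPS ether. The fallback is stepwise and non-acidic. It sets out from 29: HF·pyridine in pyridine–THF at 0 °C should remove only the TBS group to give the primary alcohol F5. Dess–Martin periodinane gives the aldehyde F6, and NaClO2, NaH2PO4 and 2-methyl-2-butene (Pinnick oxidation) give 30, where the route is rejoined.

**Further compounds**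
F1 | step 14 | 7'-ene isomer of 27 (endocyclic C7'=C8' olefin, C17' methyl) | C=C1CC[C@@H]2[C@](C)(CCC[C@@]2(C)CO[Si](C)(C)C(C)(C)C)[C@H]1C[C@@H]1C(C)=CCC[C@@H]1/C(C)=C/C[C@H]1C(C)=CC[C@H]2[C@](C)(CO[Si](c3ccccc3)(c3ccccc3)C(C)(C)C)[C@@H](O)CC[C@]12C
F2 | step 5 | acyclic-chain cycloadduct: (12S,14'S) central ring carrying the hydroxy-farnesyl chain on C12 and the N-acyl (R)-4-benzyl-oxazolidin-2-one on C14' | OC/C(C)=C/CC/C(C)=C/CC/C(C)=C/C[C@@H]1C(C)=CCC[C@@H]1C(=O)N1[C@H](Cc2ccccc2)COC1=O
F3 | step 5 | (3S,4S)-epoxy alcohol of F2 | OC[C@]1(C)O[C@H]1CC/C(C)=C/CC/C(C)=C/C[C@@H]1C(C)=CCC[C@@H]1C(=O)N1[C@H](Cc2ccccc2)COC1=O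
F4 | step 5 | tert-butyldimethylsilyl ether of F3 | CC(C)(C)[Si](C)(C)OC[C@]1(C)O[C@H]1CC/C(C)=C/CC/C(C)=C/C[C@@H]1C(C)=CCC[C@@H]1C(=O)N1[C@H](Cc2ccccc2)COC1=O
F5 | step 16 | 18-alcohol, 18'-OTBDPS | C=C1CC[C@@H]2[C@](C)(CCC[C@@]2(C)CO)[C@H]1C[C@@H]1C(C)=CCC[C@@H]1/C(C)=C/C[C@H]1C(=C)CC[C@H]2[C@](C)(CO[Si](c3ccccc3)(c3ccccc3)C(C)(C)C)CCC[C@]12C
F6 | step 16 | 18-aldehyde, 18'-OTBDPS | C=C1CC[C@@H]2[C@](C)(CCC[C@@]2(C)C=O)[C@H]1C[C@@H]1C(C)=CCC[C@@H]1/C(C)=C/C[C@H]1C(=C)CC[C@H]2[C@](C)(CO[Si](c3ccccc3)(c3ccccc3)C(C)(C)C)CCC[C@]12C
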